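**Plan**

- Numbering: C1/C5 ring fusion; C2, C3=C4(CH3) complete cyclopentene ring A; C6(OH), C7, C8, C9(OH), C10(=CH2) complete seven-membered ring B; side chain C11(CH3), C12(OAc), C13=C14, C15(CH3)2OH.
- Feature: in ring B the carbinol C9 is bonded directly to C10, the 1,1-disubstituted alkene carbon. This 2-methylenecycloheptanol unit is what a C10 alkenylmetal gives on adding to a C9 aldehyde.
- Cuts, in retrosynthetic order: C12–C13 (acetylide on a Weinreb amide), C9–C10 (Nozaki–Hiyama–Kishi), C6–C7 with O6–C12 (allylation–lactonisation), C4–CH3, C5–C6 and C1–C10 (conjugate alkynylation with aldol capture).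
- Forward order: ring A first, then a temporary cis γ-lactone (ring C) that carries C6, C7 and C11, then ring B by the key closure; the lactone is opened and the side chain finished last.
- Stereochemistry: C1 from ligand-controlled conjugate alkynylation; C5 from anti aldol capture; C6/C7 from the syn-selective allylation of the C5-branched aldehyde; C11 from kinetic enolate protonation; C9 from the ring conformation in the key closure; C12 from Noyori transfer hydrogenation.

Key step: step 15

Remark: in step 1 the ligand antipode that delivers the 3R adduct is used, and aldehyde 16 is taken as a purchased compound.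

**Route**

Step 1
Reactants: 1 cyclopent-2-en-1-one; 2 ethynyltrimethylsilane
Product: 5 (2R,3R)-2-(hydroxymethyl)-3-[(trimethylsilyl)ethynyl]cyclopentan-1-one, via alkynylalane 3 (not isolated), via aluminium enolate 4 (not isolated)
Conditions: 2, n-BuLi, Et2O, −78 → 0 °C; Me2AlCl; Ni(acac)2 (5 mol %), chiral cyanobis(oxazoline) ligand (6 mol %), 1, t-BuOMe, 0 °C; then CH2O (gas), −40 °C; aq. NH4Cl
Reagents that add atoms: formaldehyde C=O; chlorodimethylaluminium C[Al](C)Cl (its Me2Al group is in 3 and 4 only)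
Why: Nickel-catalysed enantioselective conjugate addition of the dimethylaluminium acetylide to the cyclic enone sets C1 (3R) under ligand control, and the regiodefined aluminium enolate 4 then undergoes an aldol reaction with monomeric formaldehyde anti to the alkynyl group, so that the trans ketol with C5 (2R) should result (tandem conjugate addition–aldol capture).

Step 2
Reactants: 5 (2R,3R)-2-(hydroxymethyl)-3-[(trimethylsilyl)ethynyl]cyclopentan-1-one
Product: 6 (2R,3R)-2-{[(tert-butyldimethylsilyl)oxy]methyl}-3-[(trimethylsilyl)ethynyl]cyclopentan-1-one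
Conditions: TBSCl, imidazole, CH2Cl2, 0 °C
Reagents that add atoms: tert-butyldimethylsilyl chloride CC(C)(C)[Si](C)(C)Cl
Why: Silyl ether formation at the primary alcohol stops retro-aldol cleavage and dehydration of the β-hydroxy ketone and removes the acidic proton before the enolisation that follows.

Step 3
Reactants: 6 (2R,3R)-2-{[(tert-butyldimethylsilyl)oxy]methyl}-3-[(trimethylsilyl)ethynyl]cyclopentan-1-one
Product: 8 (4R,5R)-5-{[(tert-butyldimethylsilyl)oxy]methyl}-4-[(trimethylsilyl)ethynyl]cyclopent-1-en-1-yl trifluoromethanesulfonate, via lithium enolate 7 (not isolated)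
Conditions: LiN(i-Pr)2, THF, −78 °C; then PhNTf2, −78 → 0 °C
Reagents that add atoms: N-phenylbis(trifluoromethanesulfonimide) O=S(=O)(N(c1ccccc1)S(=O)(=O)C(F)(F)F)C(F)(F)F; lithium diisopropylamide CC(C)N([Li])C(C)C (lithium in 7 only)
Why: Kinetic deprotonation by the hindered amide base takes the unsubstituted α-methylene C3 and not the substituted C5, and O-triflation of enolate 7 fixes the future C3=C4 alkene (regioselective enol triflate formation) without touching C1 or C5.

Step 4
Reactants: 8 (4R,5R)-5-{[(tert-butyldimethylsilyl)oxy]methyl}-4-[(trimethylsilyl)ethynyl]cyclopent-1-en-1-yl trifluoromethanesulfonate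
Product: 9 tert-butyldimethyl{[(1S,5R)-2-methyl-5-[(trimethylsilyl)ethynyl]cyclopent-2-en-1-yl]methoxy}silane
Conditions: MeMgBr, Fe(acac)3 (5 mol %), THF/NMP, −30 → 0 °C
Reagents that add atoms: methylmagnesium bromide C[Mg]Br
Why: Iron-catalysed cross-coupling of the alkenyl triflate with the methyl Grignard reagent (Kumada-type coupling) installs the C4 methyl group with the alkene held in place and tolerates the silyl ether and the silylalkyne.

Step 5
Reactants: 9 tert-butyldimethyl{[(1S,5R)-2-methyl-5-[(trimethylsilyl)ethynyl]cyclopent-2-en-1-yl]methoxy}silane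
Product: 10 tert-butyl{[(1S,5R)-5-ethynyl-2-methylcyclopent-2-en-1-yl]methoxy}dimethylsilane
Conditions: K2CO3 (cat.), MeOH, rt
Reagents that add atoms: none
Why: Carbonate-catalysed methanolysis of the C(sp)–Si bond (protodesilylation) frees the terminal alkyne while the primary tert-butyldimethylsilyl ether stays.

Step 6
Reactants: 10 tert-butyl{[(1S,5R)-5-ethynyl-2-methylcyclopent-2-en-1-yl]methoxy}dimethylsilane
Product: 12 tert-butyl{[(1S,5R)-5-(1-iodoethenyl)-2-methylcyclopent-2-en-1-yl]methoxy}dimethylsilane, via alkenylborane 11 (not isolated)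
Conditions: 9-iodo-9-BBN, hexane/CH2Cl2, −20 → 0 °C; then AcOH, 0 °C → rt
Reagents that add atoms: 9-iodo-9-borabicyclo[3.3.1]nonane IB1C2CCCC1CCC2 (iodine to 12; the boron residue is in 11 only)
Why: Syn haloboration of the terminal alkyne puts boron on the terminal carbon and iodine on C10, and protonolysis of the alkenyl–boron bond of 11 gives the 2-iodo-1-alkene (Markovnikov hydroiodination by haloboration–protodeboronation), a sequence selective for terminal alkynes over the trisubstituted ring alkene.

Step 7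
Reactants: 12 tert-butyl{[(1S,5R)-5-(1-iodoethenyl)-2-methylcyclopent-2-en-1-yl]methoxy}dimethylsilane
Product: 13 [(1S,5R)-5-(1-iodoethenyl)-2-methylcyclopent-2-en-1-yl]methanol
Conditions: HF·pyridine, pyridine, THF, 0 °C
Reagents that add atoms: none
Why: Buffered fluoride cleavage of the primary silyl ether (desilylation) leaves the vinyl iodide and both alkenes untouched.

Step 8
Reactants: 13 [(1S,5R)-5-(1-iodoethenyl)-2-methylcyclopent-2-en-1-yl]methanol
Product: 14 (1S,5R)-5-(1-iodoethenyl)-2-methylcyclopent-2-ene-1-carbaldehyde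
Conditions: Dess–Martin periodinane, NaHCO3, CH2Cl2, 0 °C; crude product used at once
Reagents that add atoms: none
Why: Buffered Dess–Martin oxidation gives the aldehyde without acid or base strong enough to epimerise C5 or to move the C3=C4 alkene into conjugation.

Step 9
Reactants: 15 methyl acrylate; 16 3-[(tert-butyldimethylsilyl)oxy]propanal
Product: 17 methyl 5-[(tert-butyldimethylsilyl)oxy]-3-hydroxy-2-methylidenepentanoate (racemic)
Conditions: DABCO (0.5 equiv), neat, rt
Reagents that add atoms: none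
Why: Morita–Baylis–Hillman reaction, in which the amine–acrylate zwitterion adds to the aliphatic aldehyde and loss of the amine gives the 2-methylene-3-hydroxy ester; the racemic carbinol centre is erased in the next step.

Step 10
Reactants: 17 methyl 5-[(tert-butyldimethylsilyl)oxy]-3-hydroxy-2-methylidenepentanoate
Product: 18 methyl (2Z)-2-(bromomethyl)-5-[(tert-butyldimethylsilyl)oxy]pent-2-enoate
Conditions: NBS, Me2S, CH2Cl2, 0 °C → rt
Reagents that add atoms: N-bromosuccinimide O=C1CCC(=O)N1Br
Why: Activation of the allylic alcohol as an alkoxysulfonium ion and SN2' attack of bromide (Corey–Kim-type bromination with allylic transposition) gives the more stable trisubstituted alkenoate with the chain cis to CH2Br.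

Step 11
Reactants: 14 (1S,5R)-5-(1-iodoethenyl)-2-methylcyclopent-2-ene-1-carbaldehyde; 18 methyl (2Z)-2-(bromomethyl)-5-[(tert-butyldimethylsilyl)oxy]pent-2-enoate
Product: 21 (4S,5R)-4-{2-[(tert-butyldimethylsilyl)oxy]ethyl}-5-[(1S,5R)-5-(1-iodoethenyl)-2-methylcyclopent-2-en-1-yl]-3-methylideneoxolan-2-one, via allylzinc bromide 19 (not isolated), via syn hydroxy ester 20 (not isolated)
Conditions: Zn dust, THF/sat. aq. NH4Cl, 0 °C → rt; then PPTS (cat.), toluene, 50 °C
Reagents that add atoms: zinc [Zn] (in 19 only)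
Why: Barbier-type zinc allylation (Dreiding–Schmidt reaction) in which allylzinc 19 adds through its γ-carbon in a chair transition state with the γ-substituent axial, giving the C6/C7 syn adduct 20; the aldehyde face is set by C5, with the ring alkene carbon C4 anti to the nucleophile and the C5 hydrogen turned towards the axial γ-substituent, which should give 6R,7S, and acid-catalysed lactonisation closes the cis-β,γ-disubstituted α-methylene lactone.

Step 12
Reactants: 21 (4S,5R)-4-{2-[(tert-butyldimethylsilyl)oxy]ethyl}-5-[(1S,5R)-5-(1-iodoethenyl)-2-methylcyclopent-2-en-1-yl]-3-methylideneoxolan-2-one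
Product: 23 (3R,4S,5R)-4-{2-[(tert-butyldimethylsilyl)oxy]ethyl}-5-[(1S,5R)-5-(1-iodoethenyl)-2-methylcyclopent-2-en-1-yl]-3-methyloxolan-2-one, via lactone enolate 22 (not isolated)
Conditions: LiBH(s-Bu)3, THF, −78 °C; then AcOH, −78 °C
Reagents that add atoms: lithium tri-sec-butylborohydride [Li+].CCC(C)[BH-](C(C)CC)C(C)CC (lithium in 22 only)
Why: Conjugate reduction, in which hydride adds to the exocyclic methylene carbon and enolate 22 is protonated under kinetic control on the face opposite the C6 and C7 substituents, which places the C11 methyl cis to both (11R, all-cis lactone).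

Step 13
Reactants: 23 (3R,4S,5R)-4-{2-[(tert-butyldimethylsilyl)oxy]ethyl}-5-[(1S,5R)-5-(1-iodoethenyl)-2-methylcyclopent-2-en-1-yl]-3-methyloxolan-2-one
Product: 24 (3R,4S,5R)-4-(2-hydroxyethyl)-5-[(1S,5R)-5-(1-iodoethenyl)-2-methylcyclopent-2-en-1-yl]-3-methyloxolan-2-one
Conditions: HF·pyridine, pyridine, THF, 0 °C
Reagents that add atoms: none
Why: Fluoride desilylation under weakly acidic conditions frees the C9 hydroxyl without the base that could epimerise the contra-thermodynamic C11 centre.

Step 14
Reactants: 24 (3R,4S,5R)-4-(2-hydroxyethyl)-5-[(1S,5R)-5-(1-iodoethenyl)-2-methylcyclopent-2-en-1-yl]-3-methyloxolan-2-one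
Product: 25 2-{(2R,3S,4R)-2-[(1S,5R)-5-(1-iodoethenyl)-2-methylcyclopent-2-en-1-yl]-4-methyl-5-oxooxolan-3-yl}acetaldehyde
Conditions: Dess–Martin periodinane, NaHCO3, CH2Cl2, 0 °C
Reagents that add atoms: none
Why: Dess–Martin oxidation of the primary alcohol gives the C9 aldehyde under neutral conditions that spare the vinyl iodide, the lactone and C11.

Step 15
Reactants: 25 2-{(2R,3S,4R)-2-[(1S,5R)-5-(1-iodoethenyl)-2-methylcyclopent-2-en-1-yl]-4-methyl-5-oxooxolan-3-yl}acetaldehyde
Product: 27 tricyclic 9-hydroxy lactone (1R,5S,6R,7S,9R,11R), via alkenylchromium 26 (not isolated)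
Conditions: CrCl2 (8 equiv), NiCl2 (2 mol %), degassed DMSO, rt, 0.005 M, slow addition of 25
Reagents that add atoms: chromium dichloride Cl[Cr]Cl (chromium and chloride in 26 only)
Why: CrCl2 reduces NiCl2 to zerovalent nickel, which inserts into the C10–I bond, and transmetalation to trivalent chromium gives alkenylchromium 26, which adds to the tethered C9 aldehyde (intramolecular Nozaki–Hiyama–Kishi reaction). The closest known reaction type is the nickel/chromium-mediated cyclisation of ω-formyl 2-iodoalkenes to medium-ring 2-methylenecycloalkanols. Ring B closes in a 7-exo-trig mode with respect to the carbonyl, and C9–C10 is the only skeletal bond formed. The new centre C9 is set by the substrate: the cis lactone at C6/C7 and the trans-disposed C1 and C5 substituents of ring A restrict the tether, so the chromium alkoxide should develop on the face opposite the lactone, which gives 9R. The step needs attack at the aldehyde only, which the carbonyl selectivity and low basicity of organochromium reagents secure (lactone, C11 and both alkenes untouched), and cyclisation over dimerisation, which high dilution secures. The C9 facial selectivity is expected but not guaranteed.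

Step 16
Reactants: 27 tricyclic 9-hydroxy lactone (1R,5S,6R,7S,9R,11R)
Product: 28 6,9-dihydroxy Weinreb amide (1R,5S,6R,7S,9R,11R)
Conditions: MeNH(OMe)·HCl, i-PrMgCl, THF, −20 → 0 °C; crude product silylated at once
Reagents that add atoms: N,O-dimethylhydroxylamine hydrochloride CNOC.Cl
Why: Aminolysis of the γ-lactone by the chloromagnesium amide (Weinreb amide formation) opens the ring at the acyl carbon, so C6, C7 and C11 keep their configuration and the C6 hydroxyl is freed, while a second equivalent of the amide only deprotonates the C9 hydroxyl.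

Step 17
Reactants: 28 6,9-dihydroxy Weinreb amide (1R,5S,6R,7S,9R,11R)
Product: 29 6,9-bis(triethylsilyl) ether of the Weinreb amide
Conditions: Et3SiOTf, 2,6-lutidine, CH2Cl2, −78 → 0 °C
Reagents that add atoms: triethylsilyl trifluoromethanesulfonate CC[Si](CC)(CC)OS(=O)(=O)C(F)(F)F
Why: Silyl ether formation at both secondary hydroxyls with the silyl triflate at low temperature is faster than relactonisation of the γ-hydroxy amide and masks C6–OH and C9–OH for the organometallic steps.

Step 18
Reactants: 29 6,9-bis(triethylsilyl) ether of the Weinreb amide; 30 2-methylbut-3-yn-2-ol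
Product: 32 C12 ynone carrying C≡C–C(CH3)2OH (1R,5S,6R,7S,9R,11R), via dilithium alkynoxide 31 (not isolated)
Conditions: 30, n-BuLi (2 equiv per 30), THF, −78 → 0 °C; then 29, −78 → 0 °C
Reagents that add atoms: n-butyllithium [Li]CCCC (lithium in 31 only)
Why: The acetylide end of dianion 31 adds to the Weinreb amide and the chelated tetrahedral intermediate gives the ynone only on work-up (Weinreb ketone synthesis), so over-addition does not occur and the weakly basic acetylide does not enolise C11.

Step 19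
Reactants: 32 C12 ynone (1R,5S,6R,7S,9R,11R)
Product: 33 (12R)-propargylic diol
Conditions: Ru[(R,R)-TsDPEN](p-cymene) (2 mol %), i-PrOH, rt
Reagents that add atoms: none
Why: Noyori asymmetric transfer hydrogenation of the ynone, in which the alkynyl group takes the place an aryl group normally occupies, so the (R,R)-catalyst should give the 12R propargylic alcohol (the C12 geometry of the target) under catalyst control whatever the bias of the C11 centre.

Step 20
Reactants: 33 (12R)-propargylic diol
Product: 34 (12S,13E)-allylic diol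
Conditions: NaAlH2(OCH2CH2OMe)2, THF, 0 °C → rt; aq. KNa tartrate
Reagents that add atoms: none
Why: Hydroxyl-directed trans-hydroalumination of the propargylic alcohol and protonolysis on work-up give the E-alkene only; both hydroxyls are alkoxides during the reduction, so no allene forms by elimination, and the C12 descriptor changes to S only through the change in priorities.

Step 21
Reactants: 34 (12S,13E)-allylic diol
Product: 35 12-acetate of 34
Conditions: Ac2O, pyridine, DMAP (cat.), CH2Cl2, 0 °C
Reagents that add atoms: acetic anhydride CC(=O)OC(C)=O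
Why: Esterification with acetic anhydride under nucleophilic catalysis takes the secondary allylic C12 hydroxyl and leaves the hindered tertiary C15 hydroxyl free.

Step 22
Reactants: 35 12-acetate of 34
Product: 36 CNP0213969.2
Conditions: HF·pyridine, pyridine, THF, 0 °C → rt
Reagents that add atoms: none
Why: Pyridine-buffered fluoride cleavage of the two triethylsilyl ethers (desilylation) is mild enough to keep the acetate, the tertiary allylic alcohol and the allylic C9 alcohol intact and should give the target.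

**Compound list**

1 | cyclopent-2-en-1-one | O=C1C=CCC1 | starting material
2 | ethynyltrimethylsilane | C#C[Si](C)(C)C | starting material
3 | dimethyl[(trimethylsilyl)ethynyl]aluminium (alkynylalane, not isolated) | C[Al](C)C#C[Si](C)(C)C | intermediate
4 | dimethyl{[(3R)-3-[(trimethylsilyl)ethynyl]cyclopent-1-en-1-yl]oxy}aluminium (aluminium enolate, not isolated) | C[Si](C)(C)C#C[C@@H]1CCC(O[Al](C)C)=C1 | intermediate
5 | (2R,3R)-2-(hydroxymethyl)-3-[(trimethylsilyl)ethynyl]cyclopentan-1-one (trans) | C[Si](C)(C)C#C[C@@H]1CCC(=O)[C@H]1CO | intermediate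
6 | (2R,3R)-2-{[(tert-butyldimethylsilyl)oxy]methyl}-3-[(trimethylsilyl)ethynyl]cyclopentan-1-one | C[Si](C)(C)C#C[C@@H]1CCC(=O)[C@H]1CO[Si](C)(C)C(C)(C)C | intermediate
7 | lithium (4R,5R)-5-{[(tert-butyldimethylsilyl)oxy]methyl}-4-[(trimethylsilyl)ethynyl]cyclopent-1-en-1-olate (kinetic enolate, not isolated) | C[Si](C)(C)C#C[C@@H]1CC=C(O[Li])[C@H]1CO[Si](C)(C)C(C)(C)C | intermediate
8 | (4R,5R)-5-{[(tert-butyldimethylsilyl)oxy]methyl}-4-[(trimethylsilyl)ethynyl]cyclopent-1-en-1-yl trifluoromethanesulfonate | C[Si](C)(C)C#C[C@@H]1CC=C(OS(=O)(=O)C(F)(F)F)[C@H]1CO[Si](C)(C)C(C)(C)C | intermediate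
9 | tert-butyldimethyl{[(1S,5R)-2-methyl-5-[(trimethylsilyl)ethynyl]cyclopent-2-en-1-yl]methoxy}silane | C[Si](C)(C)C#C[C@@H]1CC=C(C)[C@H]1CO[Si](C)(C)C(C)(C)C | intermediate
10 | tert-butyl{[(1S,5R)-5-ethynyl-2-methylcyclopent-2-en-1-yl]methoxy}dimethylsilane | C#C[C@@H]1CC=C(C)[C@H]1CO[Si](C)(C)C(C)(C)C | intermediate
11 | 9-[(Z)-2-iodo-2-{(1R,2S)-2-{[(tert-butyldimethylsilyl)oxy]methyl}-3-methylcyclopent-3-en-1-yl}ethenyl]-9-borabicyclo[3.3.1]nonane (boron and iodine cis, not isolated) | C1CC2CCCC(C1)B2/C=C(\I)[C@@H]1CC=C(C)[C@H]1CO[Si](C)(C)C(C)(C)C | intermediate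
12 | tert-butyl{[(1S,5R)-5-(1-iodoethenyl)-2-methylcyclopent-2-en-1-yl]methoxy}dimethylsilane | C=C(I)[C@@H]1CC=C(C)[C@H]1CO[Si](C)(C)C(C)(C)C | intermediate
13 | [(1S,5R)-5-(1-iodoethenyl)-2-methylcyclopent-2-en-1-yl]methanol | C=C(I)[C@@H]1CC=C(C)[C@H]1CO | intermediate
14 | (1S,5R)-5-(1-iodoethenyl)-2-methylcyclopent-2-ene-1-carbaldehyde | C=C(I)[C@@H]1CC=C(C)[C@H]1C=O | intermediate
15 | methyl acrylate | C=CC(=O)OC | starting material
16 | 3-[(tert-butyldimethylsilyl)oxy]propanal | CC(C)(C)[Si](C)(C)OCCC=O | starting material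
17 | methyl 5-[(tert-butyldimethylsilyl)oxy]-3-hydroxy-2-methylidenepentanoate (racemic) | C=C(C(=O)OC)C(O)CCO[Si](C)(C)C(C)(C)C | intermediate
18 | methyl (2Z)-2-(bromomethyl)-5-[(tert-butyldimethylsilyl)oxy]pent-2-enoate | COC(=O)/C(CBr)=C/CCO[Si](C)(C)C(C)(C)C | intermediate
19 | bromo[(2Z)-5-[(tert-butyldimethylsilyl)oxy]-2-(methoxycarbonyl)pent-2-en-1-yl]zinc (allylzinc bromide, not isolated) | COC(=O)/C(C[Zn]Br)=C/CCO[Si](C)(C)C(C)(C)C | intermediate
20 | methyl (3S,4R)-3-{2-[(tert-butyldimethylsilyl)oxy]ethyl}-4-hydroxy-4-[(1S,5R)-5-(1-iodoethenyl)-2-methylcyclopent-2-en-1-yl]-2-methylidenebutanoate (syn hydroxy ester, not isolated) | C=C(I)[C@@H]1CC=C(C)[C@H]1[C@H](O)[C@@H](CCO[Si](C)(C)C(C)(C)C)C(=C)C(=O)OC | intermediate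
21 | (4S,5R)-4-{2-[(tert-butyldimethylsilyl)oxy]ethyl}-5-[(1S,5R)-5-(1-iodoethenyl)-2-methylcyclopent-2-en-1-yl]-3-methylideneoxolan-2-one (cis lactone) | C=C(I)[C@@H]1CC=C(C)[C@H]1[C@@H]2OC(=O)C(=C)[C@@H]2CCO[Si](C)(C)C(C)(C)C | intermediate
22 | lithium (4S,5R)-4-{2-[(tert-butyldimethylsilyl)oxy]ethyl}-5-[(1S,5R)-5-(1-iodoethenyl)-2-methylcyclopent-2-en-1-yl]-3-methyl-4,5-dihydrofuran-2-olate (lactone enolate, not isolated) | C=C(I)[C@@H]1CC=C(C)[C@H]1[C@@H]2OC(O[Li])=C(C)[C@@H]2CCO[Si](C)(C)C(C)(C)C | intermediate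
23 | (3R,4S,5R)-4-{2-[(tert-butyldimethylsilyl)oxy]ethyl}-5-[(1S,5R)-5-(1-iodoethenyl)-2-methylcyclopent-2-en-1-yl]-3-methyloxolan-2-one (all-cis) | C=C(I)[C@@H]1CC=C(C)[C@H]1[C@@H]2OC(=O)[C@H](C)[C@@H]2CCO[Si](C)(C)C(C)(C)C | intermediate
24 | (3R,4S,5R)-4-(2-hydroxyethyl)-5-[(1S,5R)-5-(1-iodoethenyl)-2-methylcyclopent-2-en-1-yl]-3-methyloxolan-2-one | C=C(I)[C@@H]1CC=C(C)[C@H]1[C@@H]2OC(=O)[C@H](C)[C@@H]2CCO | intermediate
25 | 2-{(2R,3S,4R)-2-[(1S,5R)-5-(1-iodoethenyl)-2-methylcyclopent-2-en-1-yl]-4-methyl-5-oxooxolan-3-yl}acetaldehyde (vinyl iodide aldehyde) | C=C(I)[C@@H]1CC=C(C)[C@H]1[C@@H]2OC(=O)[C@H](C)[C@@H]2CC=O | intermediate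
26 | alkenylchromium dichloride: 25 with CrCl2 in place of iodine on C10 (not isolated) | C=C([Cr](Cl)Cl)[C@@H]1CC=C(C)[C@H]1[C@@H]2OC(=O)[C@H](C)[C@@H]2CC=O | intermediate
27 | tricyclic 9-hydroxy lactone (1R,5S,6R,7S,9R,11R): ring A (C3=C4, 4-methyl) trans-fused at C1/C5 to ring B with 10-methylidene and 9-OH; cis γ-lactone O6–C12(=O)–C11(CH3)–C7 | C=C1[C@H](O)C[C@@H]([C@@H](C)C(=O)O3)[C@@H]3[C@@H]2C(C)=CC[C@@H]12 | intermediate
28 | 6,9-dihydroxy Weinreb amide (1R,5S,6R,7S,9R,11R): bicyclic 6,9-diol with CH(CH3)C(=O)N(OCH3)CH3 on C7 | C=C1[C@H](O)C[C@@H]([C@@H](C)C(=O)N(C)OC)[C@@H](O)[C@@H]2C(C)=CC[C@@H]12 | intermediate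
29 | 6,9-bis(triethylsilyl) ether of 28 | C=C1[C@H](O[Si](CC)(CC)CC)C[C@@H]([C@@H](C)C(=O)N(C)OC)[C@@H](O[Si](CC)(CC)CC)[C@@H]2C(C)=CC[C@@H]12 | intermediate
30 | 2-methylbut-3-yn-2-ol | CC(C)(O)C#C | starting material
31 | dilithium salt of 30 (lithium acetylide and lithium alkoxide, not isolated) | [Li]C#CC(C)(C)O[Li] | intermediate
32 | C12 ynone (1R,5S,6R,7S,9R,11R): C12(=O)–C≡C–C(CH3)2OH, 6,9-bis(triethylsilyl) ether | C=C1[C@H](O[Si](CC)(CC)CC)C[C@@H]([C@@H](C)C(=O)C#CC(C)(C)O)[C@@H](O[Si](CC)(CC)CC)[C@@H]2C(C)=CC[C@@H]12 | intermediate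
33 | (12R)-propargylic diol (1R,5S,6R,7S,9R,11R,12R), 6,9-bis(triethylsilyl) ether | C=C1[C@H](O[Si](CC)(CC)CC)C[C@@H]([C@@H](C)[C@H](C#CC(C)(C)O)O)[C@@H](O[Si](CC)(CC)CC)[C@@H]2C(C)=CC[C@@H]12 | intermediate
34 | (12S,13E)-allylic diol (1R,5S,6R,7S,9R,11R,12S), 6,9-bis(triethylsilyl) ether | C=C1[C@H](O[Si](CC)(CC)CC)C[C@@H]([C@@H](C)[C@H](/C=C/C(C)(C)O)O)[C@@H](O[Si](CC)(CC)CC)[C@@H]2C(C)=CC[C@@H]12 | intermediate
35 | 12-acetate of 34 | C=C1[C@H](O[Si](CC)(CC)CC)C[C@@H]([C@@H](C)[C@H](/C=C/C(C)(C)O)OC(C)=O)[C@@H](O[Si](CC)(CC)CC)[C@@H]2C(C)=CC[C@@H]12 | intermediate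
36 | CNP0213969.2, (1R,5S,6R,7S,9R,11R,12S,13E)-12-acetoxy-6,9,15-triol | C=C1[C@H](O)C[C@@H]([C@@H](C)[C@H](/C=C/C(C)(C)O)OC(C)=O)[C@@H](O)[C@@H]2C(C)=CC[C@@H]12 | target

**Step count**

Total: 22 steps. Longest linear sequence: 20 steps (steps 1–8 and 11–22, from cyclopent-2-en-1-one); steps 9 and 10 make the side branch.

**Steps most likely to fail**

Step 15. The ring closure may show poor facial selectivity at C9, because the preference rests only on the conformation of the forming seven-membered ring. Fallback: the mixture of 27 and the C9 epimer F1 is oxidised with Dess–Martin periodinane to the α-methylene ketone F2. Reduction of this ketone with (S)-2-methyl-CBS-oxazaborolidine and catecholborane at low temperature, with the methylene-bearing C10 as the large group, should set 9R under reagent control and return to 27. C9 is then set by carbonyl reduction and no longer during the carbon–carbon bond formation.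

Step 11. The allylzinc may attack the wrong face of the C5-branched aldehyde, and 14 may enolise at C5 (epimerisation, or migration of the ring alkene into conjugation) before it is captured. Fallback: starting from bromide 18, copper-catalysed borylation (B2pin2, CuCl, KOt-Bu, THF) gives the isolable allylboronate methyl (2E)-5-[(tert-butyldimethylsilyl)oxy]-2-[(4,4,5,5-tetramethyl-1,3,2-dioxaborolan-2-yl)methyl]pent-2-enoate F3. Its addition to 14 under a chiral phosphoric acid (the TRIP antipode matched to the required face) runs through a closed chair transition state in a neutral medium. It should give hydroxy ester 20 under catalyst control, and the same acid-catalysed lactonisation returns to 21.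

Step 1. The alkynyl transfer to the five-membered enone may be insufficiently enantioselective. Fallback: the absolute configuration is taken from the chiral pool, starting from alkynylalane 3 and (S)-4-[(tert-butyldimethylsilyl)oxy]cyclopent-2-en-1-one F4 in place of 1. Addition of 3 under Ni(acac)2/i-Bu2AlH catalysis anti to the silyloxy group, followed by formaldehyde capture, should give (2R,3R,4S)-4-[(tert-butyldimethylsilyl)oxy]-2-(hydroxymethyl)-3-[(trimethylsilyl)ethynyl]cyclopentan-1-one F5. Silylation with TBSCl and imidazole gives the bis-silyl ether F6. DBU then eliminates the ring silyloxy group to give (4R,5R)-5-{[(tert-butyldimethylsilyl)oxy]methyl}-4-[(trimethylsilyl)ethynyl]cyclopent-2-en-1-one F7. Conjugate reduction with catalytic [(Ph3P)CuH]6 and polymethylhydrosiloxane returns to 6.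

**Further compounds**

F1 | step 15 | C9 epimer of 27 (1R,5S,6R,7S,9S,11R) | C=C1[C@@H](O)C[C@@H]([C@@H](C)C(=O)O3)[C@@H]3[C@@H]2C(C)=CC[C@@H]12
F2 | step 15 | 9-oxo analogue of 27 (α-methylene ketone) | C=C1C(=O)C[C@@H]([C@@H](C)C(=O)O3)[C@@H]3[C@@H]2C(C)=CC[C@@H]12
F3 | step 11 | methyl (2E)-5-[(tert-butyldimethylsilyl)oxy]-2-[(4,4,5,5-tetramethyl-1,3,2-dioxaborolan-2-yl)methyl]pent-2-enoate | COC(=O)/C(CB1OC(C)(C)C(C)(C)O1)=C/CCO[Si](C)(C)C(C)(C)C
F4 | step 1 | (S)-4-[(tert-butyldimethylsilyl)oxy]cyclopent-2-en-1-one | C1=CC(=O)C[C@@H]1O[Si](C)(C)C(C)(C)C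
F5 | step 1 | (2R,3R,4S)-4-[(tert-butyldimethylsilyl)oxy]-2-(hydroxymethyl)-3-[(trimethylsilyl)ethynyl]cyclopentan-1-one | C[Si](C)(C)C#C[C@@H]1[C@@H](O[Si](C)(C)C(C)(C)C)CC(=O)[C@H]1CO
F6 | step 1 | (2R,3R,4S)-4-[(tert-butyldimethylsilyl)oxy]-2-{[(tert-butyldimethylsilyl)oxy]methyl}-3-[(trimethylsilyl)ethynyl]cyclopentan-1-one | C[Si](C)(C)C#C[C@@H]1[C@@H](O[Si](C)(C)C(C)(C)C)CC(=O)[C@H]1CO[Si](C)(C)C(C)(C)C
F7 | step 1 | (4R,5R)-5-{[(tert-butyldimethylsilyl)oxy]methyl}-4-[(trimethylsilyl)ethynyl]cyclopent-2-en-1-one | C[Si](C)(C)C#C[C@@H]1C=CC(=O)[C@H]1CO[Si](C)(C)C(C)(C)C
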